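Ring A of sarothralin is a phloroglucinol whose three oxygen-bearing carbons alternate with C–H, C-benzoyl and the carbon carrying the CH2 bridge to ring B. That pattern is a cyclised triketo ester, so ring A is disconnected at the bond between the bridge-bearing carbon and the C–OH para to the benzoyl group. The precursor is pyran-2-one 15: lactone C2 becomes that C–OH, C4 already carries the prenyl ether, C5 the benzoyl group, and the 6-(2-filicinylethyl) chain supplies the last ring carbon. One alkoxide treatment opens the lactone and closes ring A by Claisen condensation, fixing the site of the single ether and of the bridge.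

Key step: step 7

Remarks on the chemistry
- Ring B is written throughout as the dienol tautomer of the target SMILES; its triketone tautomers interconvert freely. The target has no stereocentre, so no step has to set configuration.
- In the ring-opened intermediate 16 the ester lies cis to the diketone carbon across the former C3=C4 bond. Because the ether oxygen outranks carbon, this geometry is E in sequence-rule terms, and 16 is drawn so.
- The alkoxide of the key step is that of prenol, so the ester formed on ring opening and any alkoxide exchange at C4 carry the same alkoxy group as the ether that must survive.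

Step 1
Reactants: 1 benzoylacetone (1-phenylbutane-1,3-dione); 2 malonyl dichloride
Product: 3 5-benzoyl-4-hydroxy-6-methylpyran-2-one
Conditions: 1 (1.1 equiv), 2 (1.0 equiv), CH2Cl2, 0 °C to 40 °C, slow N2 stream to remove HCl
Reagents that add atoms: none
Why: Cyclocondensation by twofold acylation (C-acylation of the doubly activated methylene, then lactonisation of the second acid chloride by an enol oxygen) is the established way from 1,3-diketones and malonyl dichloride to 5-acyl-4-hydroxypyran-2-ones, and closure through the acetyl enol oxygen should be preferred because it is the less hindered, more nucleophilic oxygen and leaves the aryl ketone conjugated with its phenyl ring.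

Step 2
Reactants: 3 5-benzoyl-4-hydroxy-6-methylpyran-2-one; 4 prenol (3-methylbut-2-en-1-ol)
Product: 5 5-benzoyl-6-methyl-4-(3-methylbut-2-enyloxy)pyran-2-one
Conditions: PPh3, DIAD, THF, 0 °C to rt
Reagents that add atoms: none
Why: Mitsunobu etherification, in which the vinylogous-acid 4-OH (pKa near 5) is an ideal pronucleophile and reacts at the 4-oxygen under neutral conditions, avoiding the C3-prenylation and carbonyl-oxygen alkylation that a prenyl halide with base can give, while the primary allylic alcohol is displaced by SN2 without allylic transposition.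

Step 3
Reactants: 5 5-benzoyl-6-methyl-4-(3-methylbut-2-enyloxy)pyran-2-one
Product: 7 5-benzoyl-6-[2-(dimethylamino)ethyl]-4-(3-methylbut-2-enyloxy)pyran-2-one, via lithium dienolate 6 (not isolated)
Conditions: LiN(SiMe3)2 (1.05 equiv), THF, −78 °C; then CH2=NMe2+ I− (Eschenmoser's salt), −78 °C to 0 °C
Reagents that add atoms: N,N-dimethylmethylideneammonium iodide (Eschenmoser's salt), C=[N+](C)C.[I-]
Why: Vinylogous Mannich reaction, in which the 6-methyl group (γ to the benzoyl carbonyl and vinylogously α to the lactone carbonyl) is deprotonated by the hindered amide base without attack on either carbonyl, and the extended enolate 6 takes up the iminium ion at its terminal carbon because C5 is fully substituted and attack at C3 or C5 would interrupt the pyranone conjugation.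

Step 4
Reactants: 8 phloroglucinol; 9 isobutyryl chloride
Product: 10 2-methyl-1-(2,4,6-trihydroxyphenyl)propan-1-one (phlorisobutyrophenone)
Conditions: AlCl3 (3 equiv), PhNO2/CH2Cl2, rt to 45 °C; then ice/aq. HCl
Reagents that add atoms: none
Why: Friedel–Crafts acylation of the very electron-rich, threefold-symmetric arene, which stops at the monoketone because the aluminium-chelated aryl ketone deactivates the ring.

Step 5
Reactants: 10 2-methyl-1-(2,4,6-trihydroxyphenyl)propan-1-one
Product: 12 isobutyrylfilicinic acid (3,5-dihydroxy-6,6-dimethyl-2-(2-methylpropanoyl)cyclohexa-2,4-dien-1-one), via monomethyl ketone 11 (not isolated)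
Conditions: NaOMe (3.2 equiv), MeI (2.2 equiv), MeOH, 0 °C to rt; then aq. HCl
Reagents that add atoms: iodomethane, CI
Why: Dearomatising C-alkylation of the phloroglucinol polyanion by a soft electrophile in methanol, in which the carbon that has taken the first methyl group (11) is the most electron-rich site and takes the second, while the resulting cyclic triketone is a much stronger acid whose stabilised anion is alkylated only slowly, so about two equivalents of MeI should stop the reaction at the geminal dimethyl stage.

Step 6
Reactants: 7 5-benzoyl-6-[2-(dimethylamino)ethyl]-4-(3-methylbut-2-enyloxy)pyran-2-one; 12 isobutyrylfilicinic acid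
Product: 15 5-benzoyl-6-[2-(2,6-dihydroxy-3,3-dimethyl-5-(2-methylpropanoyl)-4-oxocyclohexa-1,5-dien-1-yl)ethyl]-4-(3-methylbut-2-enyloxy)pyran-2-one, via ammonium iodide 13 (not isolated), via vinylpyranone 14 (not isolated)
Conditions: MeI, MeCN, rt; evaporate excess MeI; then 12 (1.2 equiv), i-Pr2NEt (3 equiv), MeCN, 50 °C; aq. citric acid work-up
Reagents that add atoms: none
Why: Mannich-base alkylation in its elimination–addition form, in which quaternisation turns the amine into a leaving group β to the acidic side-chain CH2, E1cB elimination releases vinylpyranone 14 only in the presence of the fully ionised triketone enolate of 12, and Michael addition through the single C–H ring carbon of that enolate to the vinyl group (conjugated with the benzoyl and lactone carbonyls) should give the C-alkylated, re-enolised adduct as the thermodynamic product.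

Step 7
Reactants: 15 5-benzoyl-6-[2-(2,6-dihydroxy-3,3-dimethyl-5-(2-methylpropanoyl)-4-oxocyclohexa-1,5-dien-1-yl)ethyl]-4-(3-methylbut-2-enyloxy)pyran-2-one
Product: 17 sarothralin, via ring-opened prenyl ester 16 (not isolated)
Conditions: Bu2Mg (4 equiv), prenol, THF, 0 °C, giving Mg(OCH2CH=CMe2)2; add 15; 65 °C; then cold 1 M HCl
Reagents that add atoms: none
Why: The alkoxide adds to the lactone carbonyl C2 and the ring opens to the magnesium-chelated diketone enolate 16, whose prenyl ester stays cis to the diketone carbon across the former C3=C4 bond (E by the sequence rules) because that geometry is inherited from the pyranone; deprotonation of the CH2 next to the former C6 carbonyl then gives the carbanion that attacks the ester, expels prenyl alkoxide and, after enolisation, leaves ring A as its magnesium phenolate, which cold acid releases. The closest known reaction type is the base-induced recyclisation of 6-alkyl-4-alkoxypyran-2-ones (masked 3,5-diketo esters) to phloroglucinol ethers by intramolecular Claisen condensation, for which magnesium alkoxides are customary reagents. The single ring closes in a 6-(enolendo)-exo-trig mode and no stereocentre is formed. The step needs C-acylation by the side-chain methylene in preference to retro-Claisen loss of the benzoyl group: the chelate of the divalent magnesium ion with the diketone shields both ketone carbonyls from alkoxide while activating the ester, reclosure through either diketone oxygen only regenerates a pyranone reversibly, no other carbon can reach the ester through a six-membered transition state, and aromatisation makes the C–C closure the only irreversible exit. Because the alkoxide is that of prenol, addition–elimination at the C4 vinylogous ester is degenerate and the prenyl ether cannot be exchanged, while ring B travels as its magnesium enolate and takes no part.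

Compound list
1 | benzoylacetone (1-phenylbutane-1,3-dione) | CC(=O)CC(=O)c1ccccc1 | starting material
2 | malonyl dichloride | O=C(Cl)CC(Cl)=O | starting material
3 | 5-benzoyl-4-hydroxy-6-methylpyran-2-one | Cc1oc(=O)cc(O)c1C(=O)c1ccccc1 | intermediate
4 | prenol (3-methylbut-2-en-1-ol) | CC(C)=CCO | starting material
5 | 5-benzoyl-6-methyl-4-(3-methylbut-2-enyloxy)pyran-2-one | Cc1oc(=O)cc(OCC=C(C)C)c1C(=O)c1ccccc1 | intermediate
6 | lithium dienolate of 5 (lithium 5-benzoyl-6-methylidene-4-(3-methylbut-2-enyloxy)-6H-pyran-2-olate, one resonance form) | [Li+].[O-]C1=CC(OCC=C(C)C)=C(C(=O)c2ccccc2)C(=C)O1 | intermediate (not isolated)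
7 | 5-benzoyl-6-[2-(dimethylamino)ethyl]-4-(3-methylbut-2-enyloxy)pyran-2-one | CN(C)CCc1oc(=O)cc(OCC=C(C)C)c1C(=O)c1ccccc1 | intermediate
8 | phloroglucinol (benzene-1,3,5-triol) | Oc1cc(O)cc(O)c1 | starting material
9 | isobutyryl chloride (2-methylpropanoyl chloride) | CC(C)C(Cl)=O | starting material
10 | 2-methyl-1-(2,4,6-trihydroxyphenyl)propan-1-one (phlorisobutyrophenone) | CC(C)C(=O)c1c(O)cc(O)cc1O | intermediate
11 | 2-methyl-1-(2,4,6-trihydroxy-3-methylphenyl)propan-1-one | CC(C)C(=O)c1c(O)cc(O)c(C)c1O | intermediate (not isolated)
12 | isobutyrylfilicinic acid (3,5-dihydroxy-6,6-dimethyl-2-(2-methylpropanoyl)cyclohexa-2,4-dien-1-one) | CC(C)C(=O)C1=C(O)C=C(O)C(C)(C)C1=O | intermediate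
13 | 2-[5-benzoyl-4-(3-methylbut-2-enyloxy)-2-oxopyran-6-yl]-N,N,N-trimethylethanaminium iodide | C[N+](C)(C)CCc1oc(=O)cc(OCC=C(C)C)c1C(=O)c1ccccc1.[I-] | intermediate (not isolated)
14 | 5-benzoyl-6-ethenyl-4-(3-methylbut-2-enyloxy)pyran-2-one | C=Cc1oc(=O)cc(OCC=C(C)C)c1C(=O)c1ccccc1 | intermediate (not isolated)
15 | 5-benzoyl-6-[2-(2,6-dihydroxy-3,3-dimethyl-5-(2-methylpropanoyl)-4-oxocyclohexa-1,5-dien-1-yl)ethyl]-4-(3-methylbut-2-enyloxy)pyran-2-one (precursor of the key step) | O=c1cc(OCC=C(C)C)c(C(=O)c2ccccc2)c(CCC3=C(O)C(C)(C)C(=O)C(C(=O)C(C)C)=C3O)o1 | intermediate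
16 | ring-opened triketo ester, drawn as the neutral chelated enol (present in the flask as its magnesium enolate): 3-methylbut-2-enyl (2E)-4-benzoyl-5-hydroxy-3-(3-methylbut-2-enyloxy)-7-(ring B)hepta-2,4-dienoate | CC(C)=CCOC(=O)/C=C(OCC=C(C)C)\C(C(=O)c1ccccc1)=C(\O)CCC1=C(O)C(C)(C)C(=O)C(C(=O)C(C)C)=C1O | intermediate (not isolated)
17 | sarothralin ([2,4-dihydroxy-3-[(2,6-dihydroxy-3,3-dimethyl-5-(2-methylpropanoyl)-4-oxocyclohexa-1,5-dien-1-yl)methyl]-6-(3-methylbut-2-enyloxy)phenyl](phenyl)methanone) | CC(C)=CCOc1cc(O)c(CC2=C(O)C(C)(C)C(=O)C(C(=O)C(C)C)=C2O)c(O)c1C(=O)c1ccccc1 | target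

Total step count: 7. Longest linear sequence: 5 steps (steps 1, 2, 3, 6 and 7, from benzoylacetone); ring B is made in 2 steps (4 and 5) and joins at step 6.

Steps most likely to fail

Step 7. Closure may stall at the ring-opened chelate, because the carbanion has to form at a secondary carbon beside the anionic ring B, or the alkoxide may cleave the benzoyl group by retro-Claisen. The fallback separates ring A formation from the union with ring B. It sets out from 5, whose unhindered 6-methyl group and absence of ring B make the same Mg(OCH2CH=CMe2)2 isomerisation easier; this should give (2,4-dihydroxy-6-(3-methylbut-2-enyloxy)phenyl)(phenyl)methanone F1. In parallel, 12 and CH2=NMe2+ I− give the Mannich base 4-[(dimethylamino)methyl]-3,5-dihydroxy-6,6-dimethyl-2-(2-methylpropanoyl)cyclohexa-2,4-dien-1-one F2. Heating F1 with F2 in dioxane at 80 °C should release dimethylamine and form the transient methylene triketone F3. F1 should capture F3 at its ring carbon between the two hydroxyl groups, which is the classical Mannich-base route to methylene-bridged acylphloroglucinols. The fallback comes back to the route at 17. Its price is that the site of bridging is then set by the nucleophilicity of F1 and no longer by the pyranone.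

Step 1. Lactonisation may go through the benzoyl oxygen, or excess acid chloride may annulate the product a second time. The fallback sets out from 1 and 2 and uses the isomeric pyranone, 5-acetyl-4-hydroxy-6-phenylpyran-2-one F4, because both pyranone isomers open to the same diketone enolate. Mitsunobu prenylation as in step 2 should give 5-acetyl-4-(3-methylbut-2-enyloxy)-6-phenylpyran-2-one F5. Mannich reaction at the acetyl methyl group (LiN(SiMe3)2, then CH2=NMe2+ I−) should give 5-[3-(dimethylamino)propanoyl]-4-(3-methylbut-2-enyloxy)-6-phenylpyran-2-one F6. Quaternisation with MeI and treatment with 12 and i-Pr2NEt, as in step 6, should give 5-[3-(2,6-dihydroxy-3,3-dimethyl-5-(2-methylpropanoyl)-4-oxocyclohexa-1,5-dien-1-yl)propanoyl]-4-(3-methylbut-2-enyloxy)-6-phenylpyran-2-one F7. The alkoxide of step 7 opens F7 at its lactone carbonyl to the same enolate, so the fallback comes back to the route at 16 and continues to 17.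

Step 6. The transient vinylpyranone may oligomerise faster than the weakly nucleophilic, hindered triketone enolate adds to it, or the enolate may react at oxygen. The fallback replaces conjugate addition by reductive alkylation. It sets out from 5: the dienolate 6 is formylated with ethyl formate to give [5-benzoyl-4-(3-methylbut-2-enyloxy)-2-oxopyran-6-yl]acetaldehyde F8. Three-component reductive alkylation of 12 with F8 (L-proline as catalyst, Hantzsch ester, CH2Cl2, rt) should pass through the Knoevenagel alkylidene triketone F9, which is reduced in the flask by hydride transfer. The fallback comes back to the route at 15 and so also bypasses step 3.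

Further compounds
F1 | step 7 | (2,4-dihydroxy-6-(3-methylbut-2-enyloxy)phenyl)(phenyl)methanone | CC(C)=CCOc1cc(O)cc(O)c1C(=O)c1ccccc1
F2 | step 7 | 4-[(dimethylamino)methyl]-3,5-dihydroxy-6,6-dimethyl-2-(2-methylpropanoyl)cyclohexa-2,4-dien-1-one | CC(C)C(=O)C1=C(O)C(CN(C)C)=C(O)C(C)(C)C1=O
F3 | step 7 | 5-hydroxy-2,2-dimethyl-6-methylidene-4-(2-methylpropanoyl)cyclohex-4-ene-1,3-dione | CC(C)C(=O)C1=C(O)C(=C)C(=O)C(C)(C)C1=O
F4 | step 1 | 5-acetyl-4-hydroxy-6-phenylpyran-2-one | CC(=O)c1c(O)cc(=O)oc1-c1ccccc1
F5 | step 1 | 5-acetyl-4-(3-methylbut-2-enyloxy)-6-phenylpyran-2-one | CC(=O)c1c(OCC=C(C)C)cc(=O)oc1-c1ccccc1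
F6 | step 1 | 5-[3-(dimethylamino)propanoyl]-4-(3-methylbut-2-enyloxy)-6-phenylpyran-2-one | CN(C)CCC(=O)c1c(OCC=C(C)C)cc(=O)oc1-c1ccccc1
F7 | step 1 | 5-[3-(2,6-dihydroxy-3,3-dimethyl-5-(2-methylpropanoyl)-4-oxocyclohexa-1,5-dien-1-yl)propanoyl]-4-(3-methylbut-2-enyloxy)-6-phenylpyran-2-one | CC(C)C(=O)C1=C(O)C(CCC(=O)c2c(OCC=C(C)C)cc(=O)oc2-c2ccccc2)=C(O)C(C)(C)C1=O
F8 | step 6 | [5-benzoyl-4-(3-methylbut-2-enyloxy)-2-oxopyran-6-yl]acetaldehyde | O=CCc1oc(=O)cc(OCC=C(C)C)c1C(=O)c1ccccc1
F9 | step 6 | 6-[2-[5-benzoyl-4-(3-methylbut-2-enyloxy)-2-oxopyran-6-yl]ethylidene]-5-hydroxy-2,2-dimethyl-4-(2-methylpropanoyl)cyclohex-4-ene-1,3-dione | CC(C)C(=O)C1=C(O)C(=CCc2oc(=O)cc(OCC=C(C)C)c2C(=O)c2ccccc2)C(=O)C(C)(C)C1=O
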